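**Retrosynthetic overview**
1. The strategy rests on C6 of the 1,2-dioxane (ring O1–O2–C3–C4–C5–C6): a quaternary carbon bearing CH3 and the C7 chain, two groups of nearly equal size, 1,4-related to C3. Its configuration is therefore taken from the geometry of an (E)-C5=C6 alkene, and O2–C6 (with C5–H, temporarily C5–Hg) is disconnected to give the open-chain C3 hydroperoxide 16.
2. 16 comes from alcohol 13 by SN2 inversion at C3 (brosylate, ketal-protected hydroperoxide). 13 is cut at C4–C5 into the (E)-alkenyllithium 12 (from 6-methylhept-5-en-2-one via alkyne and methylalumination) and epoxide 11 (from methyl (S)-3-hydroxy-2-methylpropanoate, C3 fixed by hydrolytic kinetic resolution).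
3. After the dioxane is closed the prenyl end is grown: allylic oxidation at C11, Sharpless epoxidation (C9, C10), C11=C12 Wittig with the cyclogeranyl ylide from β-cyclocitral, diimide, then C1 to the acid.
4. Ring order: ring A is bought intact; the 1,2-dioxane is formed first (step 12), the oxirane second (step 14).

Key step: step 12

Remark 1: all names keep the locants of the target chain (C1 = carboxyl carbon, C12 = CH2 on ring A; dioxane O1–O2–C3–C6; oxirane C9–C10); TBS = tert-butyldimethylsilyl.
Remark 2: 2-methoxyprop-2-yl hydroperoxide is not an article of commerce and is assumed to be made beforehand by ozonolysis of 2,3-dimethylbut-2-ene in methanol.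

**Step 1**
Reactants: 1 6-methylhept-5-en-2-one
Product: 3 6-methylhept-5-en-1-yne, via enol phosphate 2 (not isolated)
Conditions: LiN(i-Pr)2, THF, −78 °C; ClP(O)(OEt)2, −78 °C to rt; then LiN(i-Pr)2 (2.3 equiv), −78 °C to rt
Reagents that add atoms: none
Why: Kinetic deprotonation at the methyl side gives the terminal enol phosphate 2, and a second base treatment eliminates diethyl phosphate (methyl ketone to terminal alkyne conversion through an enol phosphate, an E2-type elimination) without touching the trisubstituted alkene.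

**Step 2**
Reactants: 3 6-methylhept-5-en-1-yne
Product: 5 (1E)-1-iodo-2,6-dimethylhepta-1,5-diene, via alkenylalane 4 (not isolated)
Conditions: Me3Al, Cp2ZrCl2 (0.25 equiv), CH2Cl2, 0 °C to rt; then I2, THF, −30 to 0 °C
Reagents that add atoms: trimethylaluminium C[Al](C)C; iodine II
Why: Zirconium-catalysed methylalumination of a terminal alkyne (Negishi carboalumination) adds CH3 and Al syn with CH3 on the internal carbon, and iodinolysis of the C–Al bond with retention fixes the (E) geometry that later becomes C5=C6.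

**Step 3**
Reactants: 6 methyl (2S)-3-hydroxy-2-methylpropanoate
Product: 7 methyl (2S)-3-(TBS-oxy)-2-methylpropanoate
Conditions: TBSCl, imidazole, CH2Cl2, 0 °C to rt
Reagents that add atoms: tert-butyldimethylsilyl chloride CC(C)(C)[Si](C)(C)Cl
Why: Imidazole-promoted silylation of a primary alcohol (silyl ether protection) masks C1–OH for the organometallic and oxidative steps ahead and leaves the C2 stereocentre untouched.

**Step 4**
Reactants: 7 methyl (2S)-3-(TBS-oxy)-2-methylpropanoate
Product: 8 (2S)-3-(TBS-oxy)-2-methylpropanal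
Conditions: i-Bu2AlH (1.05 equiv), CH2Cl2, −78 °C; aqueous tartrate work-up
Reagents that add atoms: none
Why: At −78 °C the tetrahedral aluminium hemiacetal from hydride addition to the ester is stable until work-up, so partial reduction of the ester to the aldehyde (i-Bu2AlH reduction) stops at 8 with the α-stereocentre C2 intact.

**Step 5**
Reactants: 8 (2S)-3-(TBS-oxy)-2-methylpropanal
Product: 9 tert-butyl(dimethyl){[(2R)-2-methylbut-3-en-1-yl]oxy}silane
Conditions: Ph3PCH3Br, KN(SiMe3)2, THF, −78 to 0 °C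
Reagents that add atoms: methyltriphenylphosphonium bromide C[P+](c1ccccc1)(c1ccccc1)c1ccccc1.[Br-]
Why: Wittig methylenation with the non-stabilised ylide at low temperature converts the aldehyde into the terminal alkene (C3=C4) faster than the α-stereocentre C2 can enolise.

**Step 6**
Reactants: 9 tert-butyl(dimethyl){[(2R)-2-methylbut-3-en-1-yl]oxy}silane
Product: 10 tert-butyl(dimethyl){(2S)-2-[(2RS)-oxiran-2-yl]propoxy}silane (both C3 epimers)
Conditions: mCPBA, NaHCO3, CH2Cl2, 0 °C to rt
Reagents that add atoms: 3-chloroperoxybenzoic acid OOC(=O)c1cccc(Cl)c1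
Why: Prilezhaev epoxidation of the monosubstituted alkene by a peracid is reliable but the allylic stereocentre C2 exerts no useful facial control, so both C3 epimers are expected and are resolved in step 7.

**Step 7**
Reactants: 10 tert-butyl(dimethyl){(2S)-2-[(2RS)-oxiran-2-yl]propoxy}silane
Product: 11 tert-butyl(dimethyl){(2S)-2-[(2S)-oxiran-2-yl]propoxy}silane
Conditions: (S,S)-(salen)Co(OAc) (0.5 mol %; trivalent cobalt, salen = N,N'-bis(3,5-di-tert-butylsalicylidene)cyclohexane-1,2-diamine dianion), H2O (0.55 equiv), THF, 0 °C to rt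
Reagents that add atoms: none
Why: Jacobsen hydrolytic kinetic resolution is catalyst-controlled for terminal epoxides: the (S,S) cobalt salen complex hydrates the (R)-configured oxirane epimer to its diol and leaves the (S)-oxirane 11, which fixes C3 (anti to the C2 methyl group) independently of C2.

**Step 8**
Reactants: 5 (1E)-1-iodo-2,6-dimethylhepta-1,5-diene; 11 tert-butyl(dimethyl){(2S)-2-[(2S)-oxiran-2-yl]propoxy}silane
Product: 13 (2S,3R,5E)-1-(TBS-oxy)-2,6,10-trimethylundeca-5,9-dien-3-ol, via alkenyllithium 12 (not isolated)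
Conditions: 5, t-BuLi (2.0 equiv), Et2O, −78 °C; then 11, BF3·OEt2, −78 °C
Reagents that add atoms: none
Why: Lithium–iodine exchange proceeds with retention of the (E) geometry and the BF3-activated terminal epoxide is opened by SN2 attack at its unsubstituted carbon C4 (epoxide opening by an organolithium with BF3), which forms C4–C5 and carries the C3 configuration of 11 unchanged into the alcohol.

**Step 9**
Reactants: 13 (2S,3R,5E)-1-(TBS-oxy)-2,6,10-trimethylundeca-5,9-dien-3-ol
Product: 14 (2S,3R,5E)-1-(TBS-oxy)-2,6,10-trimethylundeca-5,9-dien-3-yl 4-bromobenzenesulfonate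
Conditions: 4-BrC6H4SO2Cl, Et3N, DMAP, CH2Cl2, 0 °C to rt
Reagents that add atoms: 4-bromobenzenesulfonyl chloride O=S(=O)(Cl)c1ccc(Br)cc1
Why: Sulfonylation of the secondary alcohol (O–S bond formation, no C–O bond broken) turns C3–OH into a good leaving group with retention at C3.

**Step 10**
Reactants: 14 (2S,3R,5E)-1-(TBS-oxy)-2,6,10-trimethylundeca-5,9-dien-3-yl 4-bromobenzenesulfonate
Product: 15 (2S,3S,5E)-1-(TBS-oxy)-3-[(2-methoxypropan-2-yl)peroxy]-2,6,10-trimethylundeca-5,9-diene
Conditions: 2-methoxyprop-2-yl hydroperoxide, CsOH·H2O, DMF, 0 °C to rt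
Reagents that add atoms: 2-methoxyprop-2-yl hydroperoxide COC(C)(C)OO
Why: The caesium salt of the ketal-protected hydroperoxide is a weakly basic α-effect nucleophile that displaces the brosylate by SN2 with inversion, which sets the (3S) C–O–O stereocentre of the target (alkylation of a hydroperoxide anion by a secondary sulfonate).

**Step 11**
Reactants: 15 (2S,3S,5E)-1-(TBS-oxy)-3-[(2-methoxypropan-2-yl)peroxy]-2,6,10-trimethylundeca-5,9-diene
Product: 16 (2S,3S,5E)-1-(TBS-oxy)-3-hydroperoxy-2,6,10-trimethylundeca-5,9-diene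
Conditions: AcOH–THF–H2O (4:2:1), 0 °C to rt, short contact
Reagents that add atoms: none
Why: The mixed peroxyketal is far more acid-labile than the primary silyl ether or the alkenes, so mild aqueous acetic acid hydrolysis (ketal hydrolysis) should release the hydroperoxide, acetone and methanol without touching O–O.

**Step 12**
Reactants: 16 (2S,3S,5E)-1-(TBS-oxy)-3-hydroperoxy-2,6,10-trimethylundeca-5,9-diene
Product: 18 (2S,3S,6R)-1-(TBS-oxy)-3,6-epidioxy-2,6,10-trimethylundec-9-ene, via organomercurial 17 (not isolated)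
Conditions: Hg(OAc)2 (1.1 equiv), CH2Cl2, 0 °C to rt, dark; then NaBH4, 3 M aq. NaOH, 0 °C (same flask)
Reagents that add atoms: none
Why: Hg(OAc)2 adds reversibly to the (E)-C5=C6 alkene to give a mercurinium ion whose positive charge sits on the tertiary C6, and the terminal oxygen of the C3 hydroperoxide opens it at C6 anti to mercury; this is cycloperoxymercuration of an unsaturated hydroperoxide followed by hydride demercuration, a known way to 1,2-dioxanes. The dioxane (O1–O2–C3–C4–C5–C6) closes in the 6-endo-trig mode, preferred over 5-exo attack at C5 because of the Markovnikov polarisation of the trisubstituted mercurinium ion. The new stereocentre C6 is controlled by two substrate elements: in the chair transition state the C3 side chain is equatorial, and the (E) geometry then places C7 (trans to C4) equatorial and the C6 methyl group axial, which is the (3S,6R) relationship of the target, so C6 is set relative to C3. NaBH4 in aqueous NaOH then replaces the equatorial C5–HgOAc bond by C5–H through a C5 radical; this ring radical is poorly aligned for attack on O2, and cold excess hydride limits the known epoxide-forming fragmentation. The step needs regioselectivity (C6 over C5), chemoselectivity (C5=C6 over the C9=C10 prenyl alkene) and diastereoselectivity at C6; they are secured by the tertiary C6, by the absence of any nucleophile within reach of C9=C10 together with the reversibility of mercuration by the weakly electrophilic acetate salt of divalent mercury, and by the alkene geometry fixed in step 2.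

**Step 13**
Reactants: 18 (2S,3S,6R)-1-(TBS-oxy)-3,6-epidioxy-2,6,10-trimethylundec-9-ene
Product: 19 (2S,3S,6R,9E)-1-(TBS-oxy)-3,6-epidioxy-2,6,10-trimethylundec-9-en-11-ol
Conditions: SeO2 (0.3 equiv), t-BuOOH (3 equiv), salicylic acid (0.1 equiv), CH2Cl2, rt
Reagents that add atoms: selenium dioxide O=[Se]=O (oxygen carrier); tert-butyl hydroperoxide CC(C)(C)OO (terminal oxygen source)
Why: Selenium dioxide allylic oxidation (ene reaction then [2,3]-sigmatropic shift, run catalytically with t-BuOOH) attacks the only remaining alkene at its (E)-methyl group and gives the (E)-allylic alcohol, while dialkyl peroxide and silyl ether are inert to these oxidising conditions.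

**Step 14**
Reactants: 19 (2S,3S,6R,9E)-1-(TBS-oxy)-3,6-epidioxy-2,6,10-trimethylundec-9-en-11-ol
Product: 20 (2S,3S,6R,9S,10S)-1-(TBS-oxy)-9,10-epoxy-3,6-epidioxy-2,6,10-trimethylundecan-11-ol
Conditions: Ti(Oi-Pr)4, L-(+)-diethyl tartrate, t-BuOOH (anhydrous, in decane), 4 Å molecular sieves, CH2Cl2, −20 °C
Reagents that add atoms: tert-butyl hydroperoxide CC(C)(C)OO
Why: Sharpless asymmetric epoxidation of the (E)-2-methyl allylic alcohol with the titanium complex of L-(+)-diethyl tartrate delivers oxygen to the face that gives the (2S,3S)-epoxy alcohol type, here (9S,10S), under reagent control independent of the remote dioxane stereocentres.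

**Step 15**
Reactants: 20 (2S,3S,6R,9S,10S)-1-(TBS-oxy)-9,10-epoxy-3,6-epidioxy-2,6,10-trimethylundecan-11-ol
Product: 21 (2S,3S,6R,9S,10R)-1-(TBS-oxy)-9,10-epoxy-3,6-epidioxy-2,6,10-trimethylundecan-11-al
Conditions: Dess–Martin periodinane, NaHCO3, CH2Cl2, 0 °C to rt
Reagents that add atoms: none
Why: Buffered Dess–Martin oxidation converts the primary epoxy alcohol into the aldehyde under neutral conditions, and C10 carries no hydrogen so the α-centre cannot epimerise (the descriptor at C10 changes only because CHO outranks C9).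

**Step 16**
Reactants: 22 β-cyclocitral (2,6,6-trimethylcyclohex-1-ene-1-carbaldehyde)
Product: 23 β-cyclogeraniol [(2,6,6-trimethylcyclohex-1-en-1-yl)methanol]
Conditions: NaBH4, MeOH, 0 °C
Reagents that add atoms: none
Why: Borohydride 1,2-reduction of the hindered conjugated aldehyde gives the allylic alcohol β-cyclogeraniol.

**Step 17**
Reactants: 23 β-cyclogeraniol
Product: 24 triphenyl[(2,6,6-trimethylcyclohex-1-en-1-yl)methyl]phosphonium bromide
Conditions: Ph3P·HBr, MeOH, rt
Reagents that add atoms: triphenylphosphine hydrobromide [PH+](c1ccccc1)(c1ccccc1)c1ccccc1.[Br-]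
Why: Triphenylphosphine hydrobromide ionises the allylic alcohol and the phosphine captures the primary terminus of the allyl cation (phosphonium salt formation), the other terminus being a fully substituted ring carbon.

**Step 18**
Reactants: 24 triphenyl[(2,6,6-trimethylcyclohex-1-en-1-yl)methyl]phosphonium bromide; 21 (2S,3S,6R,9S,10R)-1-(TBS-oxy)-9,10-epoxy-3,6-epidioxy-2,6,10-trimethylundecan-11-al
Product: 26 (2S,3S,6R,9S,10S,11E)-1-(TBS-oxy)-9,10-epoxy-3,6-epidioxy-2,6,10-trimethyl-12-(2,6,6-trimethylcyclohex-1-en-1-yl)dodec-11-ene, via phosphorus ylide 25 (not isolated)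
Conditions: 24, NaN(SiMe3)2, THF, −78 to 0 °C; then 21, −78 °C to rt
Reagents that add atoms: none
Why: Wittig olefination between the semi-stabilised allylic ylide 25 and the non-enolisable epoxy aldehyde forms C11=C12, with the ylide added cold so that carbonyl addition outruns any attack on the O–O bond; the (11E) isomer is expected to predominate and any (11Z) isomer converges in step 19.

**Step 19**
Reactants: 26 (2S,3S,6R,9S,10S,11E)-1-(TBS-oxy)-9,10-epoxy-3,6-epidioxy-2,6,10-trimethyl-12-(2,6,6-trimethylcyclohex-1-en-1-yl)dodec-11-ene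
Product: 27 (2S,3S,6R,9S,10S)-1-(TBS-oxy)-9,10-epoxy-3,6-epidioxy-2,6,10-trimethyl-12-(2,6,6-trimethylcyclohex-1-en-1-yl)dodecane
Conditions: 2-nitrobenzenesulfonylhydrazide (excess, in portions), Et3N, CH2Cl2, rt
Reagents that add atoms: none
Why: Diimide, released in situ from the sulfonylhydrazide, transfers H2 in a concerted syn manner only to the 1,2-disubstituted C11=C12 bond (diimide reduction), since its rate falls steeply with substitution (ring A alkene untouched) and it does not cleave O–O or the oxirane.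

**Step 20**
Reactants: 27 (2S,3S,6R,9S,10S)-1-(TBS-oxy)-9,10-epoxy-3,6-epidioxy-2,6,10-trimethyl-12-(2,6,6-trimethylcyclohex-1-en-1-yl)dodecane
Product: 28 (2S,3S,6R,9S,10S)-9,10-epoxy-3,6-epidioxy-2,6,10-trimethyl-12-(2,6,6-trimethylcyclohex-1-en-1-yl)dodecan-1-ol
Conditions: Bu4NF, AcOH (1:1), THF, 0 °C to rt
Reagents that add atoms: none
Why: Fluoride-induced desilylation (Si–F bond formation) buffered with acetic acid frees C1–OH while keeping the medium too weakly basic for Kornblum–DeLaMare fragmentation at C3–H.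

**Step 21**
Reactants: 28 (2S,3S,6R,9S,10S)-9,10-epoxy-3,6-epidioxy-2,6,10-trimethyl-12-(2,6,6-trimethylcyclohex-1-en-1-yl)dodecan-1-ol
Product: 29 (2R,3S,6R,9S,10S)-9,10-epoxy-3,6-epidioxy-2,6,10-trimethyl-12-(2,6,6-trimethylcyclohex-1-en-1-yl)dodecanal
Conditions: Dess–Martin periodinane, NaHCO3, CH2Cl2, 0 °C
Reagents that add atoms: none
Why: Buffered Dess–Martin oxidation gives the aldehyde without base, so that neither epimerisation at C2 nor β-elimination of the C3 peroxide should occur, and it is used at once.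

**Step 22**
Reactants: 29 (2R,3S,6R,9S,10S)-9,10-epoxy-3,6-epidioxy-2,6,10-trimethyl-12-(2,6,6-trimethylcyclohex-1-en-1-yl)dodecanal
Product: 30 (2R,3S,6R,9S,10S)-9,10-epoxy-3,6-epidioxy-2,6,10-trimethyl-12-(2,6,6-trimethylcyclohex-1-en-1-yl)dodecanoic acid (CNP0204283.1)
Conditions: NaClO2, NaH2PO4, 2-methylbut-2-ene, t-BuOH–H2O, 0 °C to rt
Reagents that add atoms: sodium chlorite [Na+].[O-]Cl=O
Why: Pinnick oxidation (chlorite, buffered, with an alkene scavenger for HOCl) converts the aldehyde into the acid under conditions that spare the oxirane, the peroxide, the ring A alkene and the C2 stereocentre.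

**Compound list**
1 | 6-methylhept-5-en-2-one | CC(=O)CCC=C(C)C | starting material
2 | diethyl 6-methylhepta-1,5-dien-2-yl phosphate | C=C(CCC=C(C)C)OP(=O)(OCC)OCC | intermediate
3 | 6-methylhept-5-en-1-yne | C#CCCC=C(C)C | intermediate
4 | [(1E)-2,6-dimethylhepta-1,5-dien-1-yl]dimethylalane | C[Al](C)/C=C(\C)CCC=C(C)C | intermediate
5 | (1E)-1-iodo-2,6-dimethylhepta-1,5-diene | I/C=C(\C)CCC=C(C)C | intermediate
6 | methyl (2S)-3-hydroxy-2-methylpropanoate | COC(=O)[C@@H](C)CO | starting material
7 | methyl (2S)-3-(TBS-oxy)-2-methylpropanoate | COC(=O)[C@@H](C)CO[Si](C)(C)C(C)(C)C | intermediate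
8 | (2S)-3-(TBS-oxy)-2-methylpropanal | O=C[C@@H](C)CO[Si](C)(C)C(C)(C)C | intermediate
9 | tert-butyl(dimethyl){[(2R)-2-methylbut-3-en-1-yl]oxy}silane | C=C[C@@H](C)CO[Si](C)(C)C(C)(C)C | intermediate
10 | tert-butyl(dimethyl){(2S)-2-[(2RS)-oxiran-2-yl]propoxy}silane (both C3 epimers) | C1OC1[C@@H](C)CO[Si](C)(C)C(C)(C)C | intermediate
11 | tert-butyl(dimethyl){(2S)-2-[(2S)-oxiran-2-yl]propoxy}silane | C1O[C@H]1[C@@H](C)CO[Si](C)(C)C(C)(C)C | intermediate
12 | [(1E)-2,6-dimethylhepta-1,5-dien-1-yl]lithium | [Li]/C=C(\C)CCC=C(C)C | intermediate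
13 | (2S,3R,5E)-1-(TBS-oxy)-2,6,10-trimethylundeca-5,9-dien-3-ol | CC(C)=CCC/C(C)=C/C[C@H]([C@@H](C)CO[Si](C)(C)C(C)(C)C)O | intermediate
14 | (2S,3R,5E)-1-(TBS-oxy)-2,6,10-trimethylundeca-5,9-dien-3-yl 4-bromobenzenesulfonate | CC(C)=CCC/C(C)=C/C[C@H]([C@@H](C)CO[Si](C)(C)C(C)(C)C)OS(=O)(=O)c1ccc(Br)cc1 | intermediate
15 | (2S,3S,5E)-1-(TBS-oxy)-3-[(2-methoxypropan-2-yl)peroxy]-2,6,10-trimethylundeca-5,9-diene | CC(C)=CCC/C(C)=C/C[C@@H]([C@@H](C)CO[Si](C)(C)C(C)(C)C)OOC(C)(C)OC | intermediate
16 | (2S,3S,5E)-1-(TBS-oxy)-3-hydroperoxy-2,6,10-trimethylundeca-5,9-diene | CC(C)=CCC/C(C)=C/C[C@@H]([C@@H](C)CO[Si](C)(C)C(C)(C)C)OO | intermediate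
17 | (2S,3S,5S,6R)-5-(acetoxymercurio)-1-(TBS-oxy)-3,6-epidioxy-2,6,10-trimethylundec-9-ene | CC(C)=CCC[C@]1(C)[C@@H]([Hg]OC(C)=O)C[C@@H]([C@@H](C)CO[Si](C)(C)C(C)(C)C)OO1 | intermediate
18 | (2S,3S,6R)-1-(TBS-oxy)-3,6-epidioxy-2,6,10-trimethylundec-9-ene | CC(C)=CCC[C@]1(C)CC[C@@H]([C@@H](C)CO[Si](C)(C)C(C)(C)C)OO1 | intermediate
19 | (2S,3S,6R,9E)-1-(TBS-oxy)-3,6-epidioxy-2,6,10-trimethylundec-9-en-11-ol | OC/C(C)=C/CC[C@]1(C)CC[C@@H]([C@@H](C)CO[Si](C)(C)C(C)(C)C)OO1 | intermediate
20 | (2S,3S,6R,9S,10S)-1-(TBS-oxy)-9,10-epoxy-3,6-epidioxy-2,6,10-trimethylundecan-11-ol | OC[C@]1(C)O[C@H]1CC[C@]2(C)CC[C@@H]([C@@H](C)CO[Si](C)(C)C(C)(C)C)OO2 | intermediate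
21 | (2S,3S,6R,9S,10R)-1-(TBS-oxy)-9,10-epoxy-3,6-epidioxy-2,6,10-trimethylundecan-11-al | O=C[C@]1(C)O[C@H]1CC[C@]2(C)CC[C@@H]([C@@H](C)CO[Si](C)(C)C(C)(C)C)OO2 | intermediate
22 | β-cyclocitral | CC1=C(C=O)C(C)(C)CCC1 | starting material
23 | β-cyclogeraniol | CC1=C(CO)C(C)(C)CCC1 | intermediate
24 | triphenyl[(2,6,6-trimethylcyclohex-1-en-1-yl)methyl]phosphonium bromide | CC1=C(C[P+](c2ccccc2)(c2ccccc2)c2ccccc2)C(C)(C)CCC1.[Br-] | intermediate
25 | triphenyl[(2,6,6-trimethylcyclohex-1-en-1-yl)methylidene]phosphorane | CC1=C(C=P(c2ccccc2)(c2ccccc2)c2ccccc2)C(C)(C)CCC1 | intermediate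
26 | (2S,3S,6R,9S,10S,11E)-1-(TBS-oxy)-9,10-epoxy-3,6-epidioxy-2,6,10-trimethyl-12-(2,6,6-trimethylcyclohex-1-en-1-yl)dodec-11-ene | CC1=C(/C=C/[C@]2(C)O[C@H]2CC[C@]2(C)CC[C@@H]([C@@H](C)CO[Si](C)(C)C(C)(C)C)OO2)C(C)(C)CCC1 | intermediate
27 | (2S,3S,6R,9S,10S)-1-(TBS-oxy)-9,10-epoxy-3,6-epidioxy-2,6,10-trimethyl-12-(2,6,6-trimethylcyclohex-1-en-1-yl)dodecane | CC1=C(CC[C@]2(C)O[C@H]2CC[C@]2(C)CC[C@@H]([C@@H](C)CO[Si](C)(C)C(C)(C)C)OO2)C(C)(C)CCC1 | intermediate
28 | (2S,3S,6R,9S,10S)-9,10-epoxy-3,6-epidioxy-2,6,10-trimethyl-12-(2,6,6-trimethylcyclohex-1-en-1-yl)dodecan-1-ol | CC1=C(CC[C@]2(C)O[C@H]2CC[C@]2(C)CC[C@@H]([C@@H](C)CO)OO2)C(C)(C)CCC1 | intermediate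
29 | (2R,3S,6R,9S,10S)-9,10-epoxy-3,6-epidioxy-2,6,10-trimethyl-12-(2,6,6-trimethylcyclohex-1-en-1-yl)dodecanal | CC1=C(CC[C@]2(C)O[C@H]2CC[C@]2(C)CC[C@@H]([C@@H](C)C=O)OO2)C(C)(C)CCC1 | intermediate
30 | (2R,3S,6R,9S,10S)-9,10-epoxy-3,6-epidioxy-2,6,10-trimethyl-12-(2,6,6-trimethylcyclohex-1-en-1-yl)dodecanoic acid | CC1=C(CC[C@]2(C)O[C@H]2CC[C@]2(C)CC[C@@H]([C@@H](C)C(=O)O)OO2)C(C)(C)CCC1 | target

**Step count**
Total: 22 steps. Longest linear sequence: 18 steps (from 6: steps 3–15 and 18–22).

**Steps most likely to fail, with fallbacks**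

Step 10 (peroxide substitution at C3). E2 loss of the brosylate toward C4, which would give the conjugated 3,5-diene, may outrun substitution at the β-branched C3, and hydroxide in DMF may erode the silyl ether. The fallback sets out from alcohol 13 and comes back at peroxyketal 15. The alcohol would be converted at −78 °C (Tf2O, 2,6-lutidine, CH2Cl2) into (2S,3R,5E)-1-(TBS-oxy)-2,6,10-trimethylundeca-5,9-dien-3-yl trifluoromethanesulfonate F1. F1 would not be stored; it would be added at −78 °C to the pre-formed potassium salt of 2-methoxyprop-2-yl hydroperoxide (KOt-Bu, THF) and warmed only to 0 °C. The electrophile is thus generated and consumed cold, and the nucleophile is a hydroxide-free peroxide salt in an ether solvent, a change of electrophile class and of medium that should move the balance from elimination to substitution with inversion.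

Step 12 (key step). Loss of the O–O bond during demercuration (radical fragmentation to an epoxide) or incomplete 6-endo selectivity in the mercuration may lower the return. The fallback sets out from hydroperoxide 16 and comes back at dioxane 18. Halonium-induced cyclisation (N-iodosuccinimide, CH2Cl2, 0 °C) would open the iodonium ion at the tertiary C6 in the same anti, 6-endo sense and give (2S,3S,5S,6R)-1-(TBS-oxy)-3,6-epidioxy-5-iodo-2,6,10-trimethylundec-9-ene F2, an isolable compound that can be purified from any C6 epimer. The C5–I bond would then be reduced by a tin hydride chain at low temperature (Bu3SnH in high concentration, Et3B/air, toluene, −78 to 0 °C), where hydrogen transfer to the C5 radical should be faster than its fragmentation.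

Step 19 (diimide reduction). Steric shielding of C11=C12 by the quaternary C10 and by ring A may make hydrogen transfer from diimide too slow, while prolonged exposure to amine base endangers the peroxide. The fallback sets out from epoxy aldehyde 21, replaces steps 18 and 19, and comes back at 27; it forms C12–C13 instead of C11=C12, so no alkene has to be reduced. Wittig methylenation (Ph3PCH3Br, KN(SiMe3)2, THF, −78 °C) would give (2S,3S,6R,9S,10S)-1-(TBS-oxy)-9,10-epoxy-3,6-epidioxy-2,6,10-trimethyldodec-11-ene F3. Hydroboration with 9-borabicyclo[3.3.1]nonane (THF, 0 °C to rt) would give the B-alkyl borane F4, used in solution. F4 would be coupled in a B-alkyl Suzuki–Miyaura reaction (Pd(dppf)Cl2, dppf = 1,1'-bis(diphenylphosphino)ferrocene, AsPh3, Cs2CO3, DMF–THF–H2O, rt, zerovalent palladium formed in situ) with 2,6,6-trimethylcyclohex-1-en-1-yl trifluoromethanesulfonate F5. F5 would be made from commercial 2,2,6-trimethylcyclohexanone, which can enolise only toward C6 (LiN(i-Pr)2, then PhNTf2, THF, −78 °C to rt).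

**Further compounds**
F1 | step 10 | (2S,3R,5E)-1-(TBS-oxy)-2,6,10-trimethylundeca-5,9-dien-3-yl trifluoromethanesulfonate | CC(C)=CCC/C(C)=C/C[C@H]([C@@H](C)CO[Si](C)(C)C(C)(C)C)OS(=O)(=O)C(F)(F)F
F2 | step 12 | (2S,3S,5S,6R)-1-(TBS-oxy)-3,6-epidioxy-5-iodo-2,6,10-trimethylundec-9-ene | CC(C)=CCC[C@]1(C)[C@@H](I)C[C@@H]([C@@H](C)CO[Si](C)(C)C(C)(C)C)OO1
F3 | step 19 | (2S,3S,6R,9S,10S)-1-(TBS-oxy)-9,10-epoxy-3,6-epidioxy-2,6,10-trimethyldodec-11-ene | C=C[C@]1(C)O[C@H]1CC[C@]2(C)CC[C@@H]([C@@H](C)CO[Si](C)(C)C(C)(C)C)OO2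
F4 | step 19 | 9-[(3S,4S,7R,10S,11S)-12-(TBS-oxy)-3,4-epoxy-7,10-epidioxy-3,7,11-trimethyldodecyl]-9-borabicyclo[3.3.1]nonane | B1(CC[C@]2(C)O[C@H]2CC[C@]2(C)CC[C@@H]([C@@H](C)CO[Si](C)(C)C(C)(C)C)OO2)C2CCCC1CCC2
F5 | step 19 | 2,6,6-trimethylcyclohex-1-en-1-yl trifluoromethanesulfonate | CC1=C(OS(=O)(=O)C(F)(F)F)C(C)(C)CCC1
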